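**Assumption:** the target has no stereocentre (it is achiral), so no enantiocontrol is needed; the only stereo-elements in the route are one racemic carbinol and two alkene geometries, all erased before the end.

## Retrosynthetic overview

1. Malabaricone C ⇐ one-pot hydrogenation/hydrogenolysis of a tetra-O-benzyl 2,8-dienone (both C=C bonds and all four benzyl ethers are removed in the last step).
2. Dienone ⇐ dehydration of a β-hydroxy ketone ⇐ key intermolecular directed aldol (C2–C3 bond) between the lithium enolate of 2',6'-bis(benzyloxy)acetophenone and 7-[3,4-bis(benzyloxy)phenyl]hept-6-enal.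
3. Aldehyde ⇐ alcohol ⇐ acid ⇐ Wittig reaction of 3,4-bis(benzyloxy)benzaldehyde with the ylide from 6-bromohexanoic acid and PPh3.
4. Ketone ⇐ double O-benzylation of 2',6'-dihydroxyacetophenone.
5. No ring is formed in the route: both benzene rings are bought in.

## Route

**Step 1**
Reactants: 1 2',6'-dihydroxyacetophenone
Product: 2 2',6'-bis(benzyloxy)acetophenone
Conditions: BnBr (2.5 equiv), K2CO3 (4 equiv), n-Bu4NI (cat.), DMF, 70 °C, 12 h
Reagents that add atoms: benzyl bromide, BrCc1ccccc1
Why: Williamson ether synthesis; K2CO3 in hot DMF deprotonates both hydrogen-bonded phenols and excess BnBr alkylates them on oxygen, masking the acidic OH groups for the enolate chemistry and setting up a final hydrogenolysis.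

**Step 2**
Reactants: 3 6-bromohexanoic acid
Product: 4 (5-carboxypentyl)triphenylphosphonium bromide
Conditions: PPh3 (1.05 equiv), MeCN, reflux, 48 h; crystallise from MeCN/Et2O
Reagents that add atoms: triphenylphosphine, c1ccc(cc1)P(c1ccccc1)c1ccccc1
Why: SN2 quaternisation of PPh3 by a primary alkyl bromide (phosphonium salt formation), which tolerates the free carboxylic acid.

**Step 3**
Reactants: 4 (5-carboxypentyl)triphenylphosphonium bromide; 5 3,4-bis(benzyloxy)benzaldehyde
Product: 7 (6Z)-7-[3,4-bis(benzyloxy)phenyl]hept-6-enoic acid (Z major; minor E isomer carried along), via carboxylate ylide 6 (not isolated)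
Conditions: 4 (1.3 equiv), NaN(SiMe3)2 (2.6 equiv), THF, 0 °C, 1 h; then 5, −78 °C → rt; aq. HCl to pH 2, acid–base extraction
Reagents that add atoms: none
Why: Wittig olefination with a non-stabilised ylide (one equivalent of base for CO2H, one for the α-CH) gives the styrenyl acid mainly as the Z isomer; the geometry is irrelevant because this alkene is saturated in step 8, and the acid is freed from Ph3PO by extraction into base.

**Step 4**
Reactants: 7 (6Z)-7-[3,4-bis(benzyloxy)phenyl]hept-6-enoic acid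
Product: 8 (6Z)-7-[3,4-bis(benzyloxy)phenyl]hept-6-en-1-ol
Conditions: LiAlH4 (2 equiv), THF, 0 °C → rt, 3 h; H2O, 15% aq. NaOH, H2O work-up
Reagents that add atoms: none
Why: LiAlH4 reduction of a carboxylic acid to the primary alcohol; the isolated styrenyl alkene and the benzyl ethers are inert to hydride.

**Step 5**
Reactants: 8 (6Z)-7-[3,4-bis(benzyloxy)phenyl]hept-6-en-1-ol
Product: 9 (6Z)-7-[3,4-bis(benzyloxy)phenyl]hept-6-enal
Conditions: Dess–Martin periodinane (1.2 equiv), CH2Cl2, 0 °C → rt, 1 h; used promptly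
Reagents that add atoms: none
Why: Dess–Martin oxidation stops cleanly at the aldehyde under neutral, anhydrous conditions and leaves the electron-rich styrene and the benzyl ethers untouched.

**Step 6 (key step)**
Reactants: 2 2',6'-bis(benzyloxy)acetophenone; 9 (6Z)-7-[3,4-bis(benzyloxy)phenyl]hept-6-enal
Product: 11 (8Z)-1-[2,6-bis(benzyloxy)phenyl]-9-[3,4-bis(benzyloxy)phenyl]-3-hydroxynon-8-en-1-one (racemic at C3), via lithium enolate 10 (not isolated)
Conditions: 2 (1.2 equiv), LiN(i-Pr)2 (1.25 equiv), THF, −78 °C, 45 min; then 9 (1.0 equiv) dropwise, −78 °C, 1 h; sat. aq. NH4Cl at −78 °C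
Reagents that add atoms: none
Why: directed (crossed) aldol addition; the methyl ketone has a single enolisable site and a carbonyl shielded by two ortho benzyloxy groups, so it is converted completely into its lithium enolate before the enolisable aldehyde is added cold, and the C2–C3 bond forms without self-condensation (the new carbinol centre is racemic and is destroyed in step 7).

**Step 7**
Reactants: 11 (8Z)-1-[2,6-bis(benzyloxy)phenyl]-9-[3,4-bis(benzyloxy)phenyl]-3-hydroxynon-8-en-1-one
Product: 13 (2E,8Z)-1-[2,6-bis(benzyloxy)phenyl]-9-[3,4-bis(benzyloxy)phenyl]nona-2,8-dien-1-one, via mesylate 12 (not isolated)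
Conditions: MsCl (1.5 equiv), Et3N (3 equiv), CH2Cl2, 0 °C, 30 min; then DBU (2 equiv), 0 °C → rt, 2 h
Reagents that add atoms: none
Why: activation of the β-hydroxyl as its mesylate followed by base-induced β-elimination (E1cB) gives the conjugated enone as the thermodynamically favoured E isomer; no stereocentre remains.

**Step 8**
Reactants: 13 (2E,8Z)-1-[2,6-bis(benzyloxy)phenyl]-9-[3,4-bis(benzyloxy)phenyl]nona-2,8-dien-1-one
Product: 14 malabaricone C, 1-(2,6-dihydroxyphenyl)-9-(3,4-dihydroxyphenyl)nonan-1-one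
Conditions: H2 (1 atm), Pd/C (10 wt%), EtOAc/MeOH 1:1, rt, monitored by LC-MS; filtration and concentration under argon
Reagents that add atoms: none
Why: heterogeneous catalytic hydrogenation saturates both C=C bonds (fast) and then hydrogenolyses the four aryl benzyl ethers, while the hindered, doubly hydrogen-bonded 2,6-dihydroxyaryl ketone resists reduction under neutral conditions; the product is achiral.

## Compound list

1 | 2',6'-dihydroxyacetophenone | CC(=O)c1c(O)cccc1O | starting material
2 | 2',6'-bis(benzyloxy)acetophenone | CC(=O)c1c(OCc2ccccc2)cccc1OCc1ccccc1 | intermediate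
3 | 6-bromohexanoic acid | OC(=O)CCCCCBr | starting material
4 | (5-carboxypentyl)triphenylphosphonium bromide | [Br-].OC(=O)CCCCC[P+](c1ccccc1)(c1ccccc1)c1ccccc1 | intermediate
5 | 3,4-bis(benzyloxy)benzaldehyde | O=Cc1ccc(OCc2ccccc2)c(OCc2ccccc2)c1 | starting material
6 | sodium 6-(triphenylphosphoranylidene)hexanoate (carboxylate ylide) | [Na+].[O-]C(=O)CCCCC=P(c1ccccc1)(c1ccccc1)c1ccccc1 | intermediate (not isolated)
7 | (6Z)-7-[3,4-bis(benzyloxy)phenyl]hept-6-enoic acid (Z major) | OC(=O)CCCC/C=C\c1ccc(OCc2ccccc2)c(OCc2ccccc2)c1 | intermediate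
8 | (6Z)-7-[3,4-bis(benzyloxy)phenyl]hept-6-en-1-ol | OCCCCC/C=C\c1ccc(OCc2ccccc2)c(OCc2ccccc2)c1 | intermediate
9 | (6Z)-7-[3,4-bis(benzyloxy)phenyl]hept-6-enal | O=CCCCC/C=C\c1ccc(OCc2ccccc2)c(OCc2ccccc2)c1 | intermediate
10 | lithium 1-[2,6-bis(benzyloxy)phenyl]ethen-1-olate (lithium enolate of 2) | [Li+].[O-]C(=C)c1c(OCc2ccccc2)cccc1OCc1ccccc1 | intermediate (not isolated)
11 | (8Z)-1-[2,6-bis(benzyloxy)phenyl]-9-[3,4-bis(benzyloxy)phenyl]-3-hydroxynon-8-en-1-one (racemic) | O=C(CC(O)CCCC/C=C\c1ccc(OCc2ccccc2)c(OCc2ccccc2)c1)c1c(OCc2ccccc2)cccc1OCc1ccccc1 | intermediate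
12 | (8Z)-1-[2,6-bis(benzyloxy)phenyl]-9-[3,4-bis(benzyloxy)phenyl]-1-oxonon-8-en-3-yl methanesulfonate (racemic) | O=C(CC(OS(C)(=O)=O)CCCC/C=C\c1ccc(OCc2ccccc2)c(OCc2ccccc2)c1)c1c(OCc2ccccc2)cccc1OCc1ccccc1 | intermediate (not isolated)
13 | (2E,8Z)-1-[2,6-bis(benzyloxy)phenyl]-9-[3,4-bis(benzyloxy)phenyl]nona-2,8-dien-1-one | O=C(/C=C/CCCC/C=C\c1ccc(OCc2ccccc2)c(OCc2ccccc2)c1)c1c(OCc2ccccc2)cccc1OCc1ccccc1 | intermediate
14 | malabaricone C, 1-(2,6-dihydroxyphenyl)-9-(3,4-dihydroxyphenyl)nonan-1-one | O=C(CCCCCCCCc1ccc(O)c(O)c1)c1c(O)cccc1O | target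

## Step count and risks

Total step count: 8. Longest linear sequence: 7 steps (steps 2–8, from 6-bromohexanoic acid 3); the ketone branch (step 1) joins at step 6.

**Most likely to fail, first: step 6 (aldol).** The enolisable aldehyde 9 can be deprotonated by the enolate instead of being attacked, and the aldolate can revert. The fallback replaces the aldol by C-alkylation of a β-keto ester; it sets out from 2 and 8 and comes back to the route at 14. Ketone 2 is condensed with diethyl carbonate (NaH, THF, reflux; Claisen condensation) to give ethyl 3-[2,6-bis(benzyloxy)phenyl]-3-oxopropanoate F1. Alcohol 8 is converted with CBr4/PPh3 (CH2Cl2, 0 °C; Appel reaction) into 1,2-bis(benzyloxy)-4-[(1Z)-7-bromohept-1-en-1-yl]benzene F2. Alkylation of F1 with F2 (K2CO3, cat. n-Bu4NI, acetone, reflux) gives ethyl (8Z)-2-[2,6-bis(benzyloxy)benzoyl]-9-[3,4-bis(benzyloxy)phenyl]non-8-enoate F3. Saponification and decarboxylation (NaOH, EtOH/H2O, reflux; then aq. HCl, 60 °C) give (8Z)-1-[2,6-bis(benzyloxy)phenyl]-9-[3,4-bis(benzyloxy)phenyl]non-8-en-1-one F4, which under the conditions of step 8 gives 14.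

**Second: step 8 (global hydrogenation).** The risks are over-reduction of the aryl ketone, incomplete debenzylation, and, if an ortho benzyl ether is cleaved before the enone is saturated, oxa-Michael closure to a chromanone. The fallback separates the two events; it sets out from 13 and comes back at 14. Hydrogenation over Pd/C poisoned with Ph2S (H2 1 atm, EtOAc, rt) saturates only the two alkenes and gives 1-[2,6-bis(benzyloxy)phenyl]-9-[3,4-bis(benzyloxy)phenyl]nonan-1-one F5. Non-reductive debenzylation with BCl3 and pentamethylbenzene as benzyl-cation scavenger (CH2Cl2, −78 °C) then gives 14.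

**Third: step 3 (Wittig with the carboxylate ylide).** The doubly deprotonated ylide is poorly soluble and can give low conversion. The fallback brings the chain in at the alcohol oxidation level, so acid 7 and the LiAlH4 step are bypassed; it sets out from 5 and comes back at 8. Commercial 6-bromohexan-1-ol and PPh3 (MeCN, reflux) give (6-hydroxyhexyl)triphenylphosphonium bromide F6. Its alkoxide ylide (NaN(SiMe3)2, 2.2 equiv, THF, 0 °C) reacts with 5 (−78 °C → rt) in a Z-selective Wittig olefination to give 8 directly.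

## Further compounds

F1 | step 6 | ethyl 3-[2,6-bis(benzyloxy)phenyl]-3-oxopropanoate | CCOC(=O)CC(=O)c1c(OCc2ccccc2)cccc1OCc1ccccc1
F2 | step 6 | 1,2-bis(benzyloxy)-4-[(1Z)-7-bromohept-1-en-1-yl]benzene | BrCCCCC/C=C\c1ccc(OCc2ccccc2)c(OCc2ccccc2)c1
F3 | step 6 | ethyl (8Z)-2-[2,6-bis(benzyloxy)benzoyl]-9-[3,4-bis(benzyloxy)phenyl]non-8-enoate (racemic) | CCOC(=O)C(CCCCC/C=C\c1ccc(OCc2ccccc2)c(OCc2ccccc2)c1)C(=O)c1c(OCc2ccccc2)cccc1OCc1ccccc1
F4 | step 6 | (8Z)-1-[2,6-bis(benzyloxy)phenyl]-9-[3,4-bis(benzyloxy)phenyl]non-8-en-1-one | O=C(CCCCCC/C=C\c1ccc(OCc2ccccc2)c(OCc2ccccc2)c1)c1c(OCc2ccccc2)cccc1OCc1ccccc1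
F5 | step 8 | 1-[2,6-bis(benzyloxy)phenyl]-9-[3,4-bis(benzyloxy)phenyl]nonan-1-one | O=C(CCCCCCCCc1ccc(OCc2ccccc2)c(OCc2ccccc2)c1)c1c(OCc2ccccc2)cccc1OCc1ccccc1
F6 | step 3 | (6-hydroxyhexyl)triphenylphosphonium bromide | [Br-].OCCCCCC[P+](c1ccccc1)(c1ccccc1)c1ccccc1
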